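Remark on the chemistry (assumption): the SMILES is read as the 5S,6S,7R,8R isomer in germacrane numbering (fused-ring name 3aR,4R,11S,11aS), with C2 and C9 cis across C1=C10 and a (Z)-2-methylbut-2-enoate (angelate) on O8; chromium species 15 and 22 are written without their solvent ligands.

## The problem

The target is a melampolide-type germacranolide; in germacrane numbering a ten-membered carbocycle (ring A, C1–C10) is trans-fused at C6–C7 to an α-methylene-γ-butyrolactone (ring B: O6–C6–C7–C11–C12, with C13H2= on C11), C10 carries the C14 methyl ester, C4 the C15 methylene, C5 a free hydroxyl and C8 the angelate. Ring A is the first difficulty: a strained medium ring with three sp2 ring atoms (C1, C10, C4), whose only endocyclic alkene, C1=C10, has C2 and C9 cis (E by the sequence rule because of C14), and which offers a handle for closure at only four bonds (C4–C5, C6–C7, C7–C8, C1=C10). The second is the run of four contiguous stereocentres C5 (S), C6 (S), C7 (R), C8 (R): a threo 5,6-dioxygenation, a trans lactone, and O8 syn to C6 when C9–C8–C7–C11 is drawn as a zigzag. C6, once held in the flat five-membered ring B, is the centre best placed to control C7 (attack anti to its substituent); C7 and the allyl geometry can then control C8, and C6 can control C5 through the ring being closed. O5, O6 and O8 must be told apart, and because O6 and O8 are both γ to C12 an open-chain hydroxy ester could lactonize in either direction. The functionality is fragile: the methylene lactone and the C1=C10 enoate are Michael acceptors, the angelate goes over to the tiglate when its acyl group is activated in the presence of nucleophiles, and C7–H and C9–H2 invite base-mediated alkene migration. The feature that makes the key step possible is the array O8–C8–C7–C11(=C13)–C12(=O)–O6–C6: a homoallylic alcohol (C8–OH, C7, C11=C13) whose allyl unit C13–C11–C7 lies in ring B. This is the retron of the addition of a 3-(bromomethyl)butenolide-derived allylmetal (double bond C7=C11 inside ring B, C6 already carrying the ring oxygen and its configuration) to a C8 aldehyde.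

## Retrosynthesis

**23 ⇒ 21 (C4–C5).** The last bond made is C4–C5, between the vinylic carbon C4 and the carbinol carbon C5. Forward, the alkenylchromium 22, made in the flask from the 2-iodo-1-alkene of 21, adds to the C5 aldehyde (intramolecular Nozaki–Hiyama–Kishi reaction). This cut is preferred to its neighbours because it is the only ring bond whose formation gives the C4(=C15H2)–C5(OH) array in one operation, needs no protecting group, and tolerates the enoate, the methylene lactone and the angelate. Closure at C6–C7 or C7–C8 would spend the allylation on the ring and leave C5 to be made elsewhere. 21 is acyclic apart from ring B and already has three of the four stereocentres. Asked of the forward step: closure at high dilution and attack on the aldehyde face that gives 5S.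

**21 ⇒ 19 ⇒ 17 + 18 (C8–O, with inversion).** The aldehyde of 21 comes from alcohol 20 by oxidation, and 20 from silyl ether 19; O5 thus travels as a primary silyl ether. The angelate C–O bond at C8 is cut with inversion: forward, Mitsunobu esterification of the 8S alcohol 17 with angelic acid 18. The allylation below gives 8S by its normal chair transition state. The Mitsunobu reaction turns this into the needed 8R while attaching the ester without ever activating the angeloyl carbonyl, the state in which angelates isomerize. Asked: SN2 substitution at a secondary carbinol next to C7.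

**17 ⇒ 5 + 14 (C7–C8).** The C7–C8 bond is cut together with a shift of C11=C13 back to C7=C11. Forward, bromide 5 is reduced to allylchromium 15, which adds to aldehyde 14; the alkoxide is capped in the flask as silyl ether 16 and released on work-up. The cut divides the skeleton into two pieces of similar size (C5–C7 with C11–C13; C8–C10 with C14, C1–C4 and C15). It creates the methylene lactone at the moment of union, so that it never meets a base, and sets C7 and C8 from the single stereocentre C6. At the neighbouring C6–C7 cut the lactone oxygen would sit on an open chain, and C6 could direct nothing because it would itself be created. 5 has one stereocentre and 14 none; 17 has three and the whole carbon skeleton. Asked: γ-attack anti to the C6 substituent, a chair transition state, reaction of the allylic bromide but not the vinylic iodide, and survival of the β,γ-unsaturated aldehyde 14.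

**5 ⇒ 4 ⇒ 2 + 3; 2 ⇒ 1.** The C7=C11 bond of ring B is cut by ring-closing metathesis. Diene 4 is the ester of allylic alcohol 2 with 2-(bromomethyl)acrylic acid 3, and 2 is the primary silyl ether of commercial (S)-but-3-ene-1,2-diol 1, whose stereocentre becomes C6. This is three steps with no stereochemical event, against several for α-functionalization of a preformed butenolide.

**14 ⇒ 13 ⇒ 12 ⇒ 8 + 11; 8 ⇒ 6 + 7; 11 ⇒ 10 ⇒ 9.** The C1=C10 bond is cut by Horner–Wadsworth–Emmons olefination of 4-iodopent-4-enal 11 with phosphonate 8. Made early, in a fragment with no other electrophile, the olefination can follow its natural selectivity (ester trans to the new chain, hence C2 cis to C9). The C8 aldehyde is unveiled last, from silyl ether 12 via alcohol 13, because 14 is prone to double-bond migration. 8 comes from alkylation of phosphonoacetate 6 with bromide 7; 11 from pent-4-yn-1-ol 9 via iodo alcohol 10.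

## Roads not taken

Alternative 1: cut C6–C7 together with O6–C12, the disconnection most chemists would draw first for a germacranolide. Forward key step: intramolecular allylation (divalent chromium or zinc) of the C6 aldehyde of the open-chain (Z)-2-(bromomethyl)enoate A1, lactonization to the O5-silyl ether A2, then desilylation. The chosen plan is better for three reasons:
- A1 must carry C5 and C8 as preformed stereocentres in two different halves, each from its own asymmetric step. They are 1,2- and 1,4-related to the centres being made, so two independent inductions must agree inside a ten-membered transition state. In the chosen plan one purchased centre (C6) controls C7 through a rigid five-membered ring and C8 through a simple chair.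
- In the open-chain adduct O6 and O8 are both γ to C12, so the angelate must already be on O8 and pass through the reductive step to steer lactonization.
- The linear build of A1, with three differentiated oxygens, an aldehyde and an allylic bromide, is longer than the three- and four-step fragments used here.

Alternative 2: cut C1=C10. Forward key step: ring-closing metathesis of the tetraene A3 (terminal alkene at C1, 2-substituted acrylate at C10). The chosen plan is better for three reasons:
- This closure creates no stereocentre, so all four, including the threo 5,6-diol, must be set beforehand, with extra steps and protecting-group changes.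
- The ruthenium carbene at C1 must choose the acrylate over two other 1,1-disubstituted alkenes (C11=C13, an eight-membered closure, and C4=C15).
- A trisubstituted, electron-poor alkene in a strained ten-membered ring normally needs forcing conditions.

An olefination variant of the same cut would place a stabilized C10 carbanion six atoms from the Michael terminus C13 (6-endo addition).

Alternative 3: trade the C5–C10 bond for the C2–C3 bond. Forward key step: anionic oxy-Cope rearrangement of the cis-1,2-divinylcyclohexanol A4 (six-membered ring C5–C10, vinyl groups on C5 and C10) to the cyclodecenone A5, followed by C4 methylenation, C5 reduction, lactone methylenation and acylation. The chosen plan is better for four reasons: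
- A4 is no simpler than the target: five contiguous substituted ring carbons including quaternary C10, plus a C5 configuration that serves only to steer the rearrangement.
- Its alkoxide is β to the C14 ester, so retro-aldol cleavage of C5–C10 can compete with the concerted path and loosen control of the alkene geometry.
- The strongly basic conditions exclude the methylene lactone and the angelate, which would have to be added afterwards in the presence of an enolizable enoate and ketone.
- Methylenation at C4 and reduction at C5 in the ten-membered ring add further uncontrolled steps after the key step, against four here.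

Key step: step 10

## Route

Step 1
Reactants: 1 (S)-but-3-ene-1,2-diol
Product: 2 (S)-1-[(tert-butyldimethylsilyl)oxy]but-3-en-2-ol
Conditions: TBSCl (1.05 equiv), imidazole, CH2Cl2, 0 °C
Reagents that add atoms: tert-butyldimethylsilyl chloride, CC(C)(C)[Si](C)(C)Cl
Why: Sterically controlled silylation of the primary hydroxyl of a 1,2-diol; the stereocentre (future C6) is not touched.

Step 2
Reactants: 2 (S)-1-[(tert-butyldimethylsilyl)oxy]but-3-en-2-ol; 3 2-(bromomethyl)prop-2-enoic acid
Product: 4 (S)-1-[(tert-butyldimethylsilyl)oxy]but-3-en-2-yl 2-(bromomethyl)prop-2-enoate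
Conditions: DCC, DMAP (cat.), CH2Cl2, 0 °C to rt
Reagents that add atoms: none
Why: Steglich esterification of the secondary allylic alcohol; it is run cold with little DMAP so that the allylic bromide is not displaced.

Step 3
Reactants: 4 (S)-1-[(tert-butyldimethylsilyl)oxy]but-3-en-2-yl 2-(bromomethyl)prop-2-enoate
Product: 5 (S)-3-(bromomethyl)-5-{[(tert-butyldimethylsilyl)oxy]methyl}furan-2(5H)-one
Conditions: second-generation Grubbs catalyst RuCl2(=CHPh)(H2IMes)(PCy3) (5 mol%), toluene, 80 °C, 0.01 M
Reagents that add atoms: none
Why: Ring-closing metathesis of an allyl 2-substituted acrylate to the butenolide with loss of ethene; the five-membered closure is favoured, the stereocentre is not involved and ruthenium carbenes tolerate allylic bromides.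

Step 4
Reactants: 6 methyl 2-(diethoxyphosphoryl)acetate; 7 (2-bromoethoxy)(tert-butyl)dimethylsilane
Product: 8 methyl 4-[(tert-butyldimethylsilyl)oxy]-2-(diethoxyphosphoryl)butanoate (racemic)
Conditions: NaH, DMSO, rt; then 7, 60 °C
Reagents that add atoms: none
Why: SN2 C-alkylation of the phosphonoacetate anion by a primary bromide; the new stereocentre is of no consequence because it becomes sp2 in step 7.

Step 5
Reactants: 9 pent-4-yn-1-ol
Product: 10 4-iodopent-4-en-1-ol
Conditions: NaI, Me3SiCl, H2O, MeCN, rt
Reagents that add atoms: sodium iodide (acting as HI made in the flask), [Na+].[I-]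
Why: Markovnikov hydroiodination of the terminal alkyne by HI generated in the flask gives the 2-iodo-1-alkene; the hydroxyl is recovered on aqueous work-up.

Step 6
Reactants: 10 4-iodopent-4-en-1-ol
Product: 11 4-iodopent-4-enal
Conditions: Dess–Martin periodinane, NaHCO3, CH2Cl2, 0 °C to rt
Reagents that add atoms: none
Why: Dess–Martin oxidation of a primary alcohol stops at the aldehyde under buffered conditions; the vinylic iodide is inert.

Step 7
Reactants: 8 methyl 4-[(tert-butyldimethylsilyl)oxy]-2-(diethoxyphosphoryl)butanoate; 11 4-iodopent-4-enal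
Product: 12 methyl (2E)-2-{2-[(tert-butyldimethylsilyl)oxy]ethyl}-6-iodohepta-2,6-dienoate
Conditions: NaH, THF, 0 °C; then 11, −20 °C to rt
Reagents that add atoms: none
Why: Horner–Wadsworth–Emmons olefination with an α-branched phosphonoacetate; the reversible addition favours the isomer with the ester trans to the new chain (E, C2 cis to C9), and any (Z)-isomer is removed by chromatography.

Step 8
Reactants: 12 methyl (2E)-2-{2-[(tert-butyldimethylsilyl)oxy]ethyl}-6-iodohepta-2,6-dienoate
Product: 13 methyl (2E)-2-(2-hydroxyethyl)-6-iodohepta-2,6-dienoate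
Conditions: HF·pyridine, pyridine, THF, 0 °C
Reagents that add atoms: none
Why: Cleavage of a primary silyl ether by buffered HF; the mildly acidic, non-basic medium keeps the γ-hydroxy ester from lactonizing onto C14.

Step 9
Reactants: 13 methyl (2E)-2-(2-hydroxyethyl)-6-iodohepta-2,6-dienoate
Product: 14 methyl (2E)-6-iodo-2-(2-oxoethyl)hepta-2,6-dienoate
Conditions: Dess–Martin periodinane, NaHCO3, CH2Cl2, 0 °C; filtered and used at once
Reagents that add atoms: none
Why: Dess–Martin oxidation under buffered, near-neutral conditions, chosen so that the C9 methylene between the aldehyde and C10 is not enolized and C1=C10 stays in place.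

Step 10
Reactants: 5 (S)-3-(bromomethyl)-5-{[(tert-butyldimethylsilyl)oxy]methyl}furan-2(5H)-one; 14 methyl (2E)-6-iodo-2-(2-oxoethyl)hepta-2,6-dienoate
Product: 17 methyl (2E)-2-{(2S)-2-[(2S,3R)-2-{[(tert-butyldimethylsilyl)oxy]methyl}-4-methylidene-5-oxooxolan-3-yl]-2-hydroxyethyl}-6-iodohepta-2,6-dienoate, via allylchromium dichloride 15 (not isolated), via trimethylsilyl ether 16 (not isolated)
Conditions: CrCl2 (4 equiv), Me3SiCl (2 equiv), THF, 0 °C to rt, 5 (1.3 equiv) and 14 added together; then aqueous citric acid, rt
Reagents that add atoms: none
Why: Two equivalents of divalent chromium reduce the allylic C13–Br bond of 5 to the allylchromium species 15 (trivalent chromium on C13), which adds to the aldehyde of 14 through a closed six-membered chair transition state at its γ-carbon C7, the double bond moving from C7=C11 to C11=C13, so that the C7–C8 bond and the α-methylene lactone arise together; Me3SiCl caps the chromium alkoxide as 16, which keeps O8 from attacking C12 or C14, and the acidic work-up frees 17. The closest known reaction type is the chromium-mediated 2-(alkoxycarbonyl)allylation of aldehydes (Nozaki–Hiyama allylation) with 3-(bromomethyl)furan-2(5H)-ones, which gives β-(1-hydroxyalkyl)-α-methylene-γ-butyrolactones. No ring is closed: ring B is brought in intact from 5. C7 is set by C6, because the aldehyde can reach C7 of the flat butenolide only on the face opposite the CH2OTBS group, which gives the trans lactone (7R). C8 is set by the chair: the allyl unit is locked in an (E)-type geometry (C6 trans to C13 across C7=C11) and so lies pseudo-equatorial, the aldehyde residue C9 also takes an equatorial place, and the result is the anti relation of C6 and O8 along C9–C8–C7–C11, that is 8S, the configuration that step 11 inverts. The selectivities needed are secured by the substrates: divalent chromium without nickel reduces the allylic bromide but leaves the vinylic C4–I bond, the allylchromium reagent adds to the aldehyde and not to the enoate, and the neutral medium leaves the C9 methylene of 14 unenolized.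

Step 11
Reactants: 17 methyl (2E)-2-{(2S)-2-[(2S,3R)-2-{[(tert-butyldimethylsilyl)oxy]methyl}-4-methylidene-5-oxooxolan-3-yl]-2-hydroxyethyl}-6-iodohepta-2,6-dienoate; 18 (2Z)-2-methylbut-2-enoic acid (angelic acid)
Product: 19 methyl (2E)-2-{(2R)-2-[(2S,3R)-2-{[(tert-butyldimethylsilyl)oxy]methyl}-4-methylidene-5-oxooxolan-3-yl]-2-{[(2Z)-2-methylbut-2-enoyl]oxy}ethyl}-6-iodohepta-2,6-dienoate
Conditions: PPh3, DIAD, toluene, 0 °C to rt
Reagents that add atoms: none
Why: Mitsunobu esterification: the alkoxyphosphonium ion of 17 is displaced by angelate in an SN2 step, which inverts C8 from S to R; the acid acts as the nucleophile and is never acyl-activated, so its (Z)-geometry is kept.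

Step 12
Reactants: 19 methyl (2E)-2-{(2R)-2-[(2S,3R)-2-{[(tert-butyldimethylsilyl)oxy]methyl}-4-methylidene-5-oxooxolan-3-yl]-2-{[(2Z)-2-methylbut-2-enoyl]oxy}ethyl}-6-iodohepta-2,6-dienoate
Product: 20 methyl (2E)-2-{(2R)-2-[(2S,3R)-2-(hydroxymethyl)-4-methylidene-5-oxooxolan-3-yl]-2-{[(2Z)-2-methylbut-2-enoyl]oxy}ethyl}-6-iodohepta-2,6-dienoate
Conditions: HF·pyridine, pyridine, THF, 0 °C to rt
Reagents that add atoms: none
Why: Buffered HF removes the primary silyl ether without touching the angelate, the methyl ester or the methylene lactone, and without the basic fluoride that would add to the Michael acceptors.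

Step 13
Reactants: 20 methyl (2E)-2-{(2R)-2-[(2S,3R)-2-(hydroxymethyl)-4-methylidene-5-oxooxolan-3-yl]-2-{[(2Z)-2-methylbut-2-enoyl]oxy}ethyl}-6-iodohepta-2,6-dienoate
Product: 21 methyl (2E)-2-{(2R)-2-[(2S,3R)-2-formyl-4-methylidene-5-oxooxolan-3-yl]-2-{[(2Z)-2-methylbut-2-enoyl]oxy}ethyl}-6-iodohepta-2,6-dienoate
Conditions: Dess–Martin periodinane, NaHCO3, CH2Cl2, 0 °C; used at once
Reagents that add atoms: none
Why: Dess–Martin oxidation gives the C5 aldehyde under conditions mild enough to leave the adjacent, epimerizable C6 centre intact.

Step 14
Reactants: 21 methyl (2E)-2-{(2R)-2-[(2S,3R)-2-formyl-4-methylidene-5-oxooxolan-3-yl]-2-{[(2Z)-2-methylbut-2-enoyl]oxy}ethyl}-6-iodohepta-2,6-dienoate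
Product: 23 methyl (3aR,4R,6E,11S,11aS)-11-hydroxy-3,10-dimethylidene-4-{[(2Z)-2-methylbut-2-enoyl]oxy}-2-oxo-2,3,3a,4,5,8,9,10,11,11a-decahydrocyclodeca[b]furan-6-carboxylate, via alkenylchromium dichloride 22 (not isolated)
Conditions: CrCl2 (10 equiv), NiCl2 (0.1 equiv), DMSO, rt, slow addition of 21 to 2 mM; aqueous work-up
Reagents that add atoms: none
Why: Nozaki–Hiyama–Kishi reaction: zerovalent nickel inserts into the C4–I bond, transmetalation gives the alkenylchromium 22 (trivalent chromium), and this adds to the C5 aldehyde in a 10-exo-trig closure that the enoate, methylene lactone and angelate tolerate. C5 should be set by C6 and the forming ring: with the new C4–C5 bond antiperiplanar to C6–O6 (polar Felkin–Anh arrangement) and the chromium-bound oxygen turned to the outside of the ring (antiperiplanar to C6–C7), the 5S carbinol with H5 and H6 anti results.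

## Compound list

1 | (S)-but-3-ene-1,2-diol | OC[C@@H](O)C=C | starting material
2 | (S)-1-[(tert-butyldimethylsilyl)oxy]but-3-en-2-ol | CC(C)(C)[Si](C)(C)OC[C@@H](O)C=C | intermediate
3 | 2-(bromomethyl)prop-2-enoic acid | C=C(CBr)C(=O)O | starting material
4 | (S)-1-[(tert-butyldimethylsilyl)oxy]but-3-en-2-yl 2-(bromomethyl)prop-2-enoate | C=C(CBr)C(=O)O[C@H](CO[Si](C)(C)C(C)(C)C)C=C | intermediate
5 | (S)-3-(bromomethyl)-5-{[(tert-butyldimethylsilyl)oxy]methyl}furan-2(5H)-one | O=C1O[C@H](CO[Si](C)(C)C(C)(C)C)C=C1CBr | intermediate
6 | methyl 2-(diethoxyphosphoryl)acetate | CCOP(=O)(CC(=O)OC)OCC | starting material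
7 | (2-bromoethoxy)(tert-butyl)dimethylsilane | BrCCO[Si](C)(C)C(C)(C)C | starting material
8 | methyl 4-[(tert-butyldimethylsilyl)oxy]-2-(diethoxyphosphoryl)butanoate (racemic) | CCOP(=O)(OCC)C(CCO[Si](C)(C)C(C)(C)C)C(=O)OC | intermediate
9 | pent-4-yn-1-ol | C#CCCCO | starting material
10 | 4-iodopent-4-en-1-ol | C=C(I)CCCO | intermediate
11 | 4-iodopent-4-enal | C=C(I)CCC=O | intermediate
12 | methyl (2E)-2-{2-[(tert-butyldimethylsilyl)oxy]ethyl}-6-iodohepta-2,6-dienoate | CC(C)(C)[Si](C)(C)OCC/C(C(=O)OC)=C\CCC(I)=C | intermediate
13 | methyl (2E)-2-(2-hydroxyethyl)-6-iodohepta-2,6-dienoate | OCC/C(C(=O)OC)=C\CCC(I)=C | intermediate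
14 | methyl (2E)-6-iodo-2-(2-oxoethyl)hepta-2,6-dienoate | O=CC/C(C(=O)OC)=C\CCC(I)=C | intermediate
15 | dichloro{[(5S)-5-{[(tert-butyldimethylsilyl)oxy]methyl}-2-oxo-2,5-dihydrofuran-3-yl]methyl}chromium (trivalent chromium; allylchromium reagent from 5) | O=C1O[C@H](CO[Si](C)(C)C(C)(C)C)C=C1C[Cr](Cl)Cl | intermediate
16 | O8-trimethylsilyl ether of 17 | C=C1C(=O)O[C@H](CO[Si](C)(C)C(C)(C)C)[C@H]1[C@@H](O[Si](C)(C)C)C/C(C(=O)OC)=C\CCC(I)=C | intermediate
17 | methyl (2E)-2-{(2S)-2-[(2S,3R)-2-{[(tert-butyldimethylsilyl)oxy]methyl}-4-methylidene-5-oxooxolan-3-yl]-2-hydroxyethyl}-6-iodohepta-2,6-dienoate | C=C1C(=O)O[C@H](CO[Si](C)(C)C(C)(C)C)[C@H]1[C@@H](O)C/C(C(=O)OC)=C\CCC(I)=C | intermediate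
18 | (2Z)-2-methylbut-2-enoic acid (angelic acid) | C/C=C(/C)C(=O)O | starting material
19 | methyl (2E)-2-{(2R)-2-[(2S,3R)-2-{[(tert-butyldimethylsilyl)oxy]methyl}-4-methylidene-5-oxooxolan-3-yl]-2-{[(2Z)-2-methylbut-2-enoyl]oxy}ethyl}-6-iodohepta-2,6-dienoate | C=C1C(=O)O[C@H](CO[Si](C)(C)C(C)(C)C)[C@H]1[C@H](OC(=O)/C(C)=C\C)C/C(C(=O)OC)=C\CCC(I)=C | intermediate
20 | methyl (2E)-2-{(2R)-2-[(2S,3R)-2-(hydroxymethyl)-4-methylidene-5-oxooxolan-3-yl]-2-{[(2Z)-2-methylbut-2-enoyl]oxy}ethyl}-6-iodohepta-2,6-dienoate | C=C1C(=O)O[C@H](CO)[C@H]1[C@H](OC(=O)/C(C)=C\C)C/C(C(=O)OC)=C\CCC(I)=C | intermediate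
21 | methyl (2E)-2-{(2R)-2-[(2S,3R)-2-formyl-4-methylidene-5-oxooxolan-3-yl]-2-{[(2Z)-2-methylbut-2-enoyl]oxy}ethyl}-6-iodohepta-2,6-dienoate | C=C1C(=O)O[C@H](C=O)[C@H]1[C@H](OC(=O)/C(C)=C\C)C/C(C(=O)OC)=C\CCC(I)=C | intermediate
22 | alkenylchromium dichloride from 21 (C4–CrCl2 in place of C4–I; trivalent chromium) | C=C1C(=O)O[C@H](C=O)[C@H]1[C@H](OC(=O)/C(C)=C\C)C/C(C(=O)OC)=C\CCC(=C)[Cr](Cl)Cl | intermediate
23 | methyl (3aR,4R,6E,11S,11aS)-11-hydroxy-3,10-dimethylidene-4-{[(2Z)-2-methylbut-2-enoyl]oxy}-2-oxo-2,3,3a,4,5,8,9,10,11,11a-decahydrocyclodeca[b]furan-6-carboxylate (CNP0163095.1) | C=C1C(=O)O[C@H]2[C@H]1[C@H](OC(=O)/C(C)=C\C)C/C(C(=O)OC)=C\CCC(=C)[C@@H]2O | target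

## Step count and risk

Total step count: 14. Longest linear sequence: 10 steps (steps 5–14, from 9 through 10, 11, 12, 13, 14, 17, 19, 20 and 21 to 23). The branches 1 → 5 (three steps) and 6 + 7 → 8 (one step) join it at steps 10 and 7.

Steps least certain to work:

**Step 10 (key step).** Most likely to go wrong: migration of the C1=C10 double bond of 14 into conjugation with the aldehyde under the Lewis-acidic trivalent chromium before C–C bond formation is complete. Also possible are erosion of the C8 selectivity by a competing boat-like transition state and reductive 1,4-elimination of the allylchromium with opening of ring B. Incomplete selectivity at C8 is tolerable, since the minor epimer can be acylated with retention to the same ester. Fallback, setting out from 5 (with 14) and coming back at 19: 5 is stannylated with (Bu3Sn)2 and Pd(PPh3)4 (zerovalent palladium) to the allylstannane F1. F1 is added to 14 with BF3·OEt2 in CH2Cl2 at −78 °C through an open, antiperiplanar transition state. This is fast at low temperature and should be syn-selective, still anti to the C6 substituent, giving the 8R alcohol F2 directly. F2 is acylated with retention by the mixed anhydride of 18 and 2,4,6-trichlorobenzoyl chloride (Et3N, toluene, 80 °C, no nucleophilic catalyst) to give 19.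

**Step 14.** Most likely to go wrong: poor facial selectivity at C5, because the open-chain Felkin preference (carbonyl oxygen next to C7) opposes the ring-controlled arrangement argued for; intermolecular coupling is a second concern if dilution is insufficient. Fallback, setting out from 21 and coming back at 23: if the cyclization gives the 5R alcohol F3, alone or mixed with 23, the material is oxidized with Dess–Martin periodinane to the cross-conjugated enone F4. F4 is reduced under reagent control (Corey–Bakshi–Shibata reduction, catecholborane, −78 °C, with the oxazaborolidine enantiomer that delivers hydride to the face giving 5S) to 23.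

**Step 11.** Most likely to go wrong: elimination from the alkoxyphosphonium ion or failure of substitution at the hindered C8, which is flanked by the branched C7. Fallback, setting out from 17 and coming back at 19: a two-step activation and displacement through an isolated sulfonate. 17 is converted with ClCH2SO2Cl and pyridine into the chloromethanesulfonate F5, which is displaced with inversion by cesium angelate (from 18 and Cs2CO3, 18-crown-6, toluene) to give 19.

**Step 9.** Most likely to go wrong: double-bond migration (C1=C10 to C9=C10) by enolization of the C9 methylene during oxidation or on silica. Fallback, setting out from 6 (with 11) and coming back at 14: the aldehyde is carried at its final oxidation level as an acetal. 6 is alkylated with bromoacetaldehyde dimethyl acetal (NaH, DMF, heat) to the acetal phosphonate F6. Olefination of 11 with F6 gives the acetal enoate F7. Mild acid hydrolysis (aqueous formic acid, 0 °C) releases 14 in solution for direct use in step 10.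

**Step 3.** Most likely to go wrong: slow turnover at the electron-poor 1,1-disubstituted bromomethyl acrylate and loss of catalyst to the allylic bromide. Fallback, setting out from 2 and coming back at 5: 2 is acylated with methacryloyl chloride and Et3N to the methacrylate F8. Ring-closing metathesis gives the 3-methylbutenolide F9. Wohl–Ziegler bromination of the allylic methyl group (NBS, AIBN, PhCF3, reflux) gives 5.

## Further compounds

F1 | step 10 | (S)-5-{[(tert-butyldimethylsilyl)oxy]methyl}-3-[(tributylstannyl)methyl]furan-2(5H)-one | O=C1O[C@H](CO[Si](C)(C)C(C)(C)C)C=C1C[Sn](CCCC)(CCCC)CCCC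
F2 | step 10 | methyl (2E)-2-{(2R)-2-[(2S,3R)-2-{[(tert-butyldimethylsilyl)oxy]methyl}-4-methylidene-5-oxooxolan-3-yl]-2-hydroxyethyl}-6-iodohepta-2,6-dienoate (C8 epimer of 17) | C=C1C(=O)O[C@H](CO[Si](C)(C)C(C)(C)C)[C@H]1[C@H](O)C/C(C(=O)OC)=C\CCC(I)=C
F3 | step 14 | methyl (3aR,4R,6E,11R,11aS)-11-hydroxy-3,10-dimethylidene-4-{[(2Z)-2-methylbut-2-enoyl]oxy}-2-oxo-2,3,3a,4,5,8,9,10,11,11a-decahydrocyclodeca[b]furan-6-carboxylate (C5 epimer of 23) | C=C1C(=O)O[C@H]2[C@H]1[C@H](OC(=O)/C(C)=C\C)C/C(C(=O)OC)=C\CCC(=C)[C@H]2O
F4 | step 14 | C5 ketone of 23 (11-oxo compound, cross-conjugated enone) | C=C1C(=O)O[C@H]2[C@H]1[C@H](OC(=O)/C(C)=C\C)C/C(C(=O)OC)=C\CCC(=C)C2=O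
F5 | step 11 | O8-chloromethanesulfonate of 17 | C=C1C(=O)O[C@H](CO[Si](C)(C)C(C)(C)C)[C@H]1[C@@H](OS(=O)(=O)CCl)C/C(C(=O)OC)=C\CCC(I)=C
F6 | step 9 | methyl 2-(diethoxyphosphoryl)-4,4-dimethoxybutanoate (racemic) | CCOP(=O)(OCC)C(CC(OC)OC)C(=O)OC
F7 | step 9 | methyl (2E)-2-(2,2-dimethoxyethyl)-6-iodohepta-2,6-dienoate | COC(OC)C/C(C(=O)OC)=C\CCC(I)=C
F8 | step 3 | (S)-1-[(tert-butyldimethylsilyl)oxy]but-3-en-2-yl 2-methylprop-2-enoate | C=C(C)C(=O)O[C@H](CO[Si](C)(C)C(C)(C)C)C=C
F9 | step 3 | (S)-5-{[(tert-butyldimethylsilyl)oxy]methyl}-3-methylfuran-2(5H)-one | O=C1O[C@H](CO[Si](C)(C)C(C)(C)C)C=C1C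
A1 | alternative 1 | methyl (2Z,4R,6E,11S)-2-(bromomethyl)-11-[(tert-butyldimethylsilyl)oxy]-6-(methoxycarbonyl)-10-methylidene-4-{[(2Z)-2-methylbut-2-enoyl]oxy}-12-oxododeca-2,6-dienoate (open-chain bromo aldehyde) | O=C[C@@H](O[Si](C)(C)C(C)(C)C)C(=C)CC/C=C(/C(=O)OC)C[C@@H](OC(=O)/C(C)=C\C)/C=C(\CBr)C(=O)OC
A2 | alternative 1 | O5-tert-butyldimethylsilyl ether of 23 | C=C1C(=O)O[C@H]2[C@H]1[C@H](OC(=O)/C(C)=C\C)C/C(C(=O)OC)=C\CCC(=C)[C@@H]2O[Si](C)(C)C(C)(C)C
A3 | alternative 2 | methyl 2-{(2R)-2-[(2S,3R)-2-[(1S)-1-hydroxy-2-methylidenehex-5-en-1-yl]-4-methylidene-5-oxooxolan-3-yl]-2-{[(2Z)-2-methylbut-2-enoyl]oxy}ethyl}prop-2-enoate (metathesis precursor) | C=C1C(=O)O[C@H]([C@@H](O)C(=C)CCC=C)[C@H]1[C@H](OC(=O)/C(C)=C\C)CC(=C)C(=O)OC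
A4 | alternative 3 | cis-1,2-divinylcyclohexanol with the six-membered ring C5–C10: C5 hydroxyl and vinyl, C10 methyl ester and vinyl, C8 silyl ether, saturated lactone on C6–C7 | COC(=O)[C@@]1(C=C)C[C@@H](O[Si](C)(C)C(C)(C)C)[C@H]2CC(=O)O[C@@H]2[C@]1(O)C=C
A5 | alternative 3 | cyclodecenone from A4: C5 ketone, C1=C10 enoate, C8 silyl ether, saturated lactone on C6–C7 | O=C1CCC/C=C(C(=O)OC)\C[C@@H](O[Si](C)(C)C(C)(C)C)[C@H]2CC(=O)O[C@H]12
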